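The number I start from is 52.5 %, the solid ceiling: the solid reagent charged, divided by two, as a percentage of the starting material charged. It is the most target the asked flasks can hold if the solid reagent is the limiting reagent and two units of it go into each target. The midnight run suggests that count. Its last reading, at 5.00 h, shows 31 % starting material and 34 % target, so starting material lost plus target comes to 103 %, close to the 105 % of solid reagent charged. The spring run, with twice the solid reagent and twice the fresh partner, runs on to 80 % target.

in all of them: starting material 0.095 M

|  | fresh partner | solid reagent | temperature | remark | time |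
|---|---|---|---|---|---|
| midnight | 0.045 M | 0.0998 M | 55 °C | run made earlier |  |
| winter | 0.068 M | 0.0998 M | 88 °C | run made earlier |  |
| spring | 0.0902 M | 0.20 M | 55 °C | run made earlier |  |
| Tuesday's | 0.0902 M | 0.0998 M | 80 °C |  | 2.0 h |
| Thursday's | 0.0902 M | 0.0998 M | 40 °C |  | 2.0 h |
| Saturday's | 0.0902 M | 0.0998 M | 100 °C |  | 2.0 h |
| Monday's | 0.0902 M | 0.0998 M | 60 °C |  | 2.0 h |

midnight run (percent of the starting material charged)

| time / h | target / % | starting material / % |
|---|---|---|
| 0.333 | 3 | 88 |
| 0.500 | 1 | 84 |
| 0.667 | 2 | 74 |
| 1.00 | 5 | 60 |
| 1.50 | 14 | 47 |
| 3.00 | 32 | 32 |
| 5.00 | 34 | 31 |

winter run (percent of the starting material charged)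

| time / min | target / % | starting material / % |
|---|---|---|
| 10.0 | 3 | 96 |
| 20.0 | 0 | 85 |
| 30.0 | 6 | 77 |
| 40.0 | 11 | 70 |
| 50.0 | 17 | 64 |
| 60.0 | 26 | 59 |
| 80.0 | 37 | 45 |

spring run (percent of the starting material charged)

| time / h | target / % | starting material / % |
|---|---|---|
| 0.833 | 4 | 79 |
| 1.50 | 15 | 53 |
| 2.50 | 38 | 28 |
| 3.00 | 52 | 16 |
| 5.00 | 80 | 2 |

(readings scatter by 2 percentage points)

- solid, in amounts per volume of the solution: solid reagent
- at the start none of the solid reagent is in solution

- the flask with the highest amount of target, in percent of the starting material charged ("all alike" if they lie within 1.5 percentage points) (Tuesday's / Thursday's / Saturday's / Monday's / all alike)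
- final target, as a percentage of the starting material charged, in Tuesday's
- final target, as a percentage of the starting material charged, in Thursday's
- final target, as a percentage of the starting material charged, in Saturday's
- final target, as a percentage of the starting material charged, in Monday's

Two extreme flasks can be done in the head. In the hot extreme, whatever leaves the starting material turns at once into target, and once the solid reagent is used the flask stands at the ceiling. In the cold extreme, it stays held in a stage before target, and no target forms. The real flask lies between them, at the ceiling minus a correction, and I estimate that correction by the held stage, which I read as starting material lost minus target. That reading is 34 percentage points in the spring run at 55 °C and 2.50 h, and 18 points in the winter run at 88 °C and 80.0 min, smaller in the hotter run, though the times and the charges differ too. So I commit to Saturday's as highest, being hottest, and as a rough estimate, not a bound, I put it above 34.5 % and Thursday's below 18.5 %.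

The forecast gives 46 % for Saturday's, 39 % for Tuesday's, 25 % for Monday's and 12 % for Thursday's, names Saturday's as highest, and holds that “Higher temperature favours the second step”.

Saturday's gives 48.2 %, higher than the others, with Tuesday's at 43.0 %, Monday's at 29.1 % and Thursday's at 8.58 %. The correction is 4.3 points in Saturday's. In Thursday's it is 44 points, and that flask holds 37.1 % as open intermediate at 2.00 h. Left to 20.0 h, Thursday's reaches 44.9 % and Saturday's 49.5 %, each under the ceiling.

    coupling partner + fresh partner → second intermediate (k = 1.80 /M/min, Ea = 52.0 kJ/mol)
    open intermediate + second intermediate → target (k = 0.470 /M/min, Ea = 62.0 kJ/mol)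
    solid reagent ⇌ coupling partner, rate k3*(cs3 - [coupling partner]) while solid is left; crystals form when [coupling partner] > cs3 (solubility = 48.0 mM, k = 0.0270 /min)
    starting material + coupling partner → open intermediate (k = 1.40 /M/min, Ea = 52.0 kJ/mol)
    (constants at 60 °C)

Thursday's flask with 0.036 M of fresh partner keeps the solid ceiling of 52.5 %, but one fresh partner goes into each target, so its charge caps target lower, at 37.9 %. That neighbour gives 5.17 % at 2.00 h, with 51.9 % as open intermediate.

(The earlier runs and the new flask were generated by integration with constants of no real substance, noise included.)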